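**Assumption:** the target has no stereocentre and no stereogenic double bond, so it is achiral and the task reduces to making the constitution shown; sp3 centres in the transient intermediates 7, 9 and 11 are racemic and are destroyed again.

## Retrosynthetic overview

1. Target ⇐ chelation-controlled O-demethylation at C5 (peri to the carbonyl) and O-debenzylation of a 3-hydroxy-5,6,7,8-tetramethoxyflavone carrying a 2,5-bis(benzyloxy)phenyl ring B.
2. 3-OH ⇐ epoxidation of the flavone C2=C3 bond and acid rearrangement; ring C ⇐ oxidative cyclisation (O1–C2 bond) of a 2'-hydroxychalcone.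
3. Chalcone ⇐ intermolecular Claisen–Schmidt aldol condensation (the future C2–C3 bond) of 2-hydroxy-3,4,5,6-tetramethoxyacetophenone with 2,5-bis(benzyloxy)benzaldehyde.
4. Acetophenone ⇐ 3,4,5-trimethoxyphenol by C-acetylation, bromination and copper-catalysed methoxylation; aldehyde ⇐ 2,5-dihydroxybenzaldehyde by benzylation.
5. Ring order: rings A and B are bought as benzenes; ring C (the pyranone) is the only ring formed, after the aldol step.

## Route

Step 1
Reactants: 1 3,4,5-trimethoxyphenol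
Product: 2 1-(6-hydroxy-2,3,4-trimethoxyphenyl)ethan-1-one
Conditions: AcOH (solvent and acyl donor), BF3·OEt2 (Lewis-acid promoter, 3 equiv), 85 °C, 3 h; then H2O
Reagents that add atoms: acetic acid, CC(=O)O
Why: BF3-mediated Friedel–Crafts (Fries-type) C-acylation can only occur at the two equivalent free positions ortho to the phenol, and the chelated ortho-hydroxy ketone is the thermodynamic product.

Step 2
Reactants: 2 1-(6-hydroxy-2,3,4-trimethoxyphenyl)ethan-1-one
Product: 3 1-(3-bromo-2-hydroxy-4,5,6-trimethoxyphenyl)ethan-1-one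
Conditions: NBS (1.05 equiv), MeCN, 0 °C → rt, dark
Reagents that add atoms: N-bromosuccinimide, O=C1CCC(=O)N1Br
Why: Electrophilic aromatic bromination takes the single remaining ring C–H, which is ortho to the phenol and strongly activated, much faster than the ketone is brominated at its methyl group.

Step 3
Reactants: 3 1-(3-bromo-2-hydroxy-4,5,6-trimethoxyphenyl)ethan-1-one
Product: 4 1-(2-hydroxy-3,4,5,6-tetramethoxyphenyl)ethan-1-one
Conditions: NaOMe (25% in MeOH, 6 equiv), CuBr (20 mol%), DMF, 110 °C, N2; then aq. HCl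
Reagents that add atoms: sodium methoxide, [Na+].[O-]C
Why: Ullmann-type copper-catalysed methoxylation of an ortho-bromophenoxide bearing a carbonyl group is the same transformation as the 5-bromovanillin to syringaldehyde process, and the ketone is protected from self-condensation as its phenoxide.

Step 4
Reactants: 5 2,5-dihydroxybenzaldehyde
Product: 6 2,5-bis(benzyloxy)benzaldehyde
Conditions: BnBr (2.4 equiv), K2CO3 (3 equiv), DMF, 60 °C
Reagents that add atoms: benzyl bromide, BrCc1ccccc1
Why: Williamson ether synthesis masks both hydroquinone hydroxyls as benzyl ethers, which withstand base, iodine/DMSO and dioxirane and are removed later by hydrogenolysis.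

Step 5
Reactants: 4 1-(2-hydroxy-3,4,5,6-tetramethoxyphenyl)ethan-1-one; 6 2,5-bis(benzyloxy)benzaldehyde
Product: 8 (E)-3-[2,5-bis(benzyloxy)phenyl]-1-(2-hydroxy-3,4,5,6-tetramethoxyphenyl)prop-2-en-1-one, via aldol adduct 7 (not isolated)
Conditions: KOH (50% aq., 10 equiv), EtOH, rt, 36 h; then 1 M HCl to pH 3
Reagents that add atoms: none
Why: Claisen–Schmidt crossed aldol condensation of the methyl ketone enolate with the non-enolisable aldehyde forms the future C2–C3 bond, and E1cB dehydration of racemic 7 gives the conjugated E-enone.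

Step 6
Reactants: 8 (E)-3-[2,5-bis(benzyloxy)phenyl]-1-(2-hydroxy-3,4,5,6-tetramethoxyphenyl)prop-2-en-1-one
Product: 10 2-[2,5-bis(benzyloxy)phenyl]-5,6,7,8-tetramethoxy-4H-chromen-4-one, via flavanone 9 (not isolated)
Conditions: I2 (10 mol%), DMSO, 120 °C, 3 h; then aq. Na2S2O3
Reagents that add atoms: none
Why: Intramolecular oxa-Michael addition of the 2'-phenol closes ring C, and iodine-catalysed dehydrogenation with DMSO as terminal oxidant gives the flavone, removing the racemic C2 centre of 9.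

Step 7
Reactants: 10 2-[2,5-bis(benzyloxy)phenyl]-5,6,7,8-tetramethoxy-4H-chromen-4-one
Product: 12 2-[2,5-bis(benzyloxy)phenyl]-3-hydroxy-5,6,7,8-tetramethoxy-4H-chromen-4-one, via flavone epoxide 11 (not isolated)
Conditions: dimethyldioxirane (ca. 0.08 M in acetone, 3 equiv), CH2Cl2, 0 °C → rt, 24 h; evaporate; then p-TsOH·H2O (10 mol%), CH2Cl2, rt
Reagents that add atoms: dimethyldioxirane, CC1(C)OO1
Why: Dioxirane epoxidation of the enol-ether-like C2=C3 bond gives the racemic cis-fused epoxide 11, which under acid opens at C2 to the oxocarbenium ion and loses H-3 (epoxide rearrangement) to give the 3-hydroxyflavone with no stereocentre left.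

Step 8
Reactants: 12 2-[2,5-bis(benzyloxy)phenyl]-3-hydroxy-5,6,7,8-tetramethoxy-4H-chromen-4-one
Product: 13 2-(2,5-dihydroxyphenyl)-3-hydroxy-5,6,7,8-tetramethoxy-4H-chromen-4-one
Conditions: H2 (1 atm), 10% Pd/C, EtOAc/MeOH 1:1, rt; filter under N2
Reagents that add atoms: none
Why: Catalytic hydrogenolysis cleaves both aryl benzyl ethers under neutral conditions, and the chromone C2=C3 bond of a 3-hydroxyflavone and the methyl ethers are inert at 1 atm.

Step 9
Reactants: 13 2-(2,5-dihydroxyphenyl)-3-hydroxy-5,6,7,8-tetramethoxy-4H-chromen-4-one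
Product: 14 2-(2,5-dihydroxyphenyl)-3,5-dihydroxy-6,7,8-trimethoxy-4H-chromen-4-one
Conditions: BCl3 (1.0 M in CH2Cl2, 6 equiv), CH2Cl2, −20 °C → rt, 2 h; then aq. HCl, rt
Reagents that add atoms: none
Why: Chelation-controlled Lewis-acid ether cleavage: boron bridges the C4 carbonyl and the peri 5-methoxy oxygen so chloride removes only that methyl, leaving the non-chelating 6-, 7- and 8-methoxy groups untouched.

## Compound list

1 | 3,4,5-trimethoxyphenol | COc1cc(O)cc(OC)c1OC | starting material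
2 | 1-(6-hydroxy-2,3,4-trimethoxyphenyl)ethan-1-one | CC(=O)c1c(O)cc(OC)c(OC)c1OC | intermediate
3 | 1-(3-bromo-2-hydroxy-4,5,6-trimethoxyphenyl)ethan-1-one | CC(=O)c1c(O)c(Br)c(OC)c(OC)c1OC | intermediate
4 | 1-(2-hydroxy-3,4,5,6-tetramethoxyphenyl)ethan-1-one | CC(=O)c1c(O)c(OC)c(OC)c(OC)c1OC | intermediate
5 | 2,5-dihydroxybenzaldehyde | O=Cc1cc(O)ccc1O | starting material
6 | 2,5-bis(benzyloxy)benzaldehyde | O=Cc1cc(OCc2ccccc2)ccc1OCc1ccccc1 | intermediate
7 | 3-[2,5-bis(benzyloxy)phenyl]-3-hydroxy-1-(2-hydroxy-3,4,5,6-tetramethoxyphenyl)propan-1-one (racemic aldol adduct, not isolated) | COc1c(OC)c(OC)c(O)c(C(=O)CC(O)c2cc(OCc3ccccc3)ccc2OCc2ccccc2)c1OC | intermediate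
8 | (E)-3-[2,5-bis(benzyloxy)phenyl]-1-(2-hydroxy-3,4,5,6-tetramethoxyphenyl)prop-2-en-1-one | COc1c(OC)c(OC)c(O)c(C(=O)/C=C/c2cc(OCc3ccccc3)ccc2OCc2ccccc2)c1OC | intermediate
9 | 2-[2,5-bis(benzyloxy)phenyl]-5,6,7,8-tetramethoxychroman-4-one (racemic flavanone, not isolated) | COc1c(OC)c(OC)c2c(c1OC)OC(c1cc(OCc3ccccc3)ccc1OCc1ccccc1)CC2=O | intermediate
10 | 2-[2,5-bis(benzyloxy)phenyl]-5,6,7,8-tetramethoxy-4H-chromen-4-one | COc1c(OC)c(OC)c2c(=O)cc(-c3cc(OCc4ccccc4)ccc3OCc3ccccc3)oc2c1OC | intermediate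
11 | 1a-[2,5-bis(benzyloxy)phenyl]-3,4,5,6-tetramethoxy-1a,7a-dihydro-7H-oxireno[2,3-b]chromen-7-one (racemic cis-fused 2,3-epoxide of 10, not isolated) | COc1c(OC)c(OC)c2c(c1OC)OC1(c3cc(OCc4ccccc4)ccc3OCc3ccccc3)OC1C2=O | intermediate
12 | 2-[2,5-bis(benzyloxy)phenyl]-3-hydroxy-5,6,7,8-tetramethoxy-4H-chromen-4-one | COc1c(OC)c(OC)c2c(=O)c(O)c(-c3cc(OCc4ccccc4)ccc3OCc3ccccc3)oc2c1OC | intermediate
13 | 2-(2,5-dihydroxyphenyl)-3-hydroxy-5,6,7,8-tetramethoxy-4H-chromen-4-one | COc1c(OC)c(OC)c2c(=O)c(O)c(-c3cc(O)ccc3O)oc2c1OC | intermediate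
14 | 2-(2,5-dihydroxyphenyl)-3,5-dihydroxy-6,7,8-trimethoxy-4H-chromen-4-one | COc1c(OC)c(O)c2c(=O)c(O)c(-c3cc(O)ccc3O)oc2c1OC | target

## Summary

Total step count: 9. Longest linear sequence: 8 steps (steps 1, 2, 3, 5, 6, 7, 8, 9 from compound 1); step 4 is a one-step side branch.

## Steps most likely to fail, with fallbacks

**Step 3 (copper-catalysed methoxylation).** The bromide is flanked on both sides and the ring is very electron-rich, so slow substitution and proto-debromination back to 2 are the risks. The fallback sets out from compound 1 and comes back at compound 4, building the fifth oxygen before the acetyl group. Compound 1 is ortho-formylated (MgCl2, Et3N, paraformaldehyde, MeCN, reflux) to 6-hydroxy-2,3,4-trimethoxybenzaldehyde F1. Dakin oxidation (H2O2, NaOH, then acid, under N2) gives 3,4,5-trimethoxybenzene-1,2-diol F2. Exhaustive methylation (Me2SO4, K2CO3, acetone, reflux) gives pentamethoxybenzene F3. Friedel–Crafts acetylation with AcCl/AlCl3 in CH2Cl2 at the only free position gives 2,3,4,5,6-pentamethoxyacetophenone F4, which is not isolated: AlCl3 cleaves one of its two equivalent ortho-methoxy groups by chelation and delivers 4.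

**Step 7 (dioxirane epoxidation and rearrangement).** The risks are slow epoxidation of the hindered 2-aryl chromone and competing oxidation of the benzylic C–H bonds or the electron-rich rings. The fallback sets out from compound 10 and comes back at compound 12, using carbanion chemistry instead of an electrophilic oxidant. Deprotonation at C3 with LDA (THF, −78 °C) gives the 3-lithioflavone F5. Trapping with B(OMe)3 gives dimethyl {2-[2,5-bis(benzyloxy)phenyl]-5,6,7,8-tetramethoxy-4-oxo-4H-chromen-3-yl}boronate F6. Oxidation of the C–B bond with H2O2/AcOH (0 °C → rt) gives 12.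

**Step 9 (selective 5-O-demethylation on the free triol).** The risks are poor solubility of 13, interference of the 3-O-boron chelate, and over-cleavage at the 6-methoxy group. The fallback sets out from compound 10 and comes back at compound 14, unmasking the 5-oxygen at the flavone stage, where the chemistry matches the well-known conversion of 5-methoxy polymethoxyflavones into their 5-hydroxy forms. Flavone 10 is treated with BCl3 and pentamethylbenzene (CH2Cl2, −78 → 0 °C), which cleaves the 5-methyl and both benzyl ethers to give 2-(2,5-dihydroxyphenyl)-5-hydroxy-6,7,8-trimethoxy-4H-chromen-4-one F7. All three hydroxyls are benzylated (BnBr, K2CO3, KI, DMF, 80 °C) to give 5-(benzyloxy)-2-[2,5-bis(benzyloxy)phenyl]-6,7,8-trimethoxy-4H-chromen-4-one F8. Dimethyldioxirane gives the 2,3-epoxide of the tribenzyl flavone F9, which is not isolated, and p-TsOH rearranges it to 5-(benzyloxy)-2-[2,5-bis(benzyloxy)phenyl]-3-hydroxy-6,7,8-trimethoxy-4H-chromen-4-one F10. Hydrogenolysis (H2, Pd/C, EtOAc/MeOH) of all three benzyl ethers gives 14 with no Lewis-acid step at the end.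

## Further compounds

F1 | step 3 | 6-hydroxy-2,3,4-trimethoxybenzaldehyde | COc1cc(O)c(C=O)c(OC)c1OC
F2 | step 3 | 3,4,5-trimethoxybenzene-1,2-diol | COc1cc(O)c(O)c(OC)c1OC
F3 | step 3 | pentamethoxybenzene | COc1cc(OC)c(OC)c(OC)c1OC
F4 | step 3 | 2,3,4,5,6-pentamethoxyacetophenone (not isolated) | CC(=O)c1c(OC)c(OC)c(OC)c(OC)c1OC
F5 | step 7 | 3-lithio-2-[2,5-bis(benzyloxy)phenyl]-5,6,7,8-tetramethoxy-4H-chromen-4-one (not isolated) | COc1c(OC)c(OC)c2c(=O)c([Li])c(-c3cc(OCc4ccccc4)ccc3OCc3ccccc3)oc2c1OC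
F6 | step 7 | dimethyl {2-[2,5-bis(benzyloxy)phenyl]-5,6,7,8-tetramethoxy-4-oxo-4H-chromen-3-yl}boronate | COc1c(OC)c(OC)c2c(=O)c(B(OC)OC)c(-c3cc(OCc4ccccc4)ccc3OCc3ccccc3)oc2c1OC
F7 | step 9 | 2-(2,5-dihydroxyphenyl)-5-hydroxy-6,7,8-trimethoxy-4H-chromen-4-one | COc1c(OC)c(O)c2c(=O)cc(-c3cc(O)ccc3O)oc2c1OC
F8 | step 9 | 5-(benzyloxy)-2-[2,5-bis(benzyloxy)phenyl]-6,7,8-trimethoxy-4H-chromen-4-one | COc1c(OC)c(OCc3ccccc3)c2c(=O)cc(-c3cc(OCc4ccccc4)ccc3OCc3ccccc3)oc2c1OC
F9 | step 9 | 3-(benzyloxy)-1a-[2,5-bis(benzyloxy)phenyl]-4,5,6-trimethoxy-1a,7a-dihydro-7H-oxireno[2,3-b]chromen-7-one... given here as the racemic cis-fused 2,3-epoxide of F8 (not isolated) | COc1c(OC)c(OCc3ccccc3)c2c(c1OC)OC1(c3cc(OCc4ccccc4)ccc3OCc3ccccc3)OC1C2=O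
F10 | step 9 | 5-(benzyloxy)-2-[2,5-bis(benzyloxy)phenyl]-3-hydroxy-6,7,8-trimethoxy-4H-chromen-4-one | COc1c(OC)c(OCc3ccccc3)c2c(=O)c(O)c(-c3cc(OCc4ccccc4)ccc3OCc3ccccc3)oc2c1OC
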